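The quinone ring (numbered C1=O, C2–OMe, C3–H, C4=O, C5–Me, C6–pentacosyl) is opened at the C2=C3 enol-ether bond. The 1,2,4-oxygen pattern lets C2 be read as an ester carbonyl and C3 as the methyl group of the C4 ketone, so the ring is closed by a Claisen condensation. In one operation, the anion of ethyl 1,3-dithiane-2-carboxylate (C1 masked as a dithiane, C2 as the ester) adds to 3-methylbut-3-en-2-one (C3–C6) and the acyclic keto ester so formed cyclises at C2–C3. Oxidative unmasking, O-methylation and a late decarboxylative radical alkylation at C6 with hexacosanoic acid finish the synthesis.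

Key step: step 1

Remark on the chemistry: the target is achiral. Compounds 1, 2 and 9 are taken as purchasable. The one stereocentre formed on the way (C5 in 3, 4 and 5) is racemic and is erased in step 2.

Step 1
Reactants: 1 3-methylbut-3-en-2-one; 2 ethyl 1,3-dithiane-2-carboxylate
Product: 4 (±)-10-methyl-1,5-dithiaspiro[5.5]undecane-7,9-dione, via Michael adduct 3 (not isolated)
Conditions: KOt-Bu (0.1 equiv), THF, 0 °C, slow addition of 1; then KOt-Bu (2.2 equiv), THF/t-BuOH, 60 °C; aq. HCl work-up
Reagents that add atoms: none
Why: KOt-Bu deprotonates 2 to a soft carbanion stabilised by two sulfur atoms and the ester, which adds in conjugate fashion to the unsubstituted CH2 terminus of enone 1 (forming C1–C6); proton transfer then gives the methyl-ketone enolate of 3, whose C3 attacks the ester carbonyl C2 and expels ethoxide. The closest known reaction type is the Michael–Claisen (dimedone-type) cyclohexane-1,3-dione annulation of an enone with an ester-stabilised carbanion. The six-membered ring closes at C2–C3 in a 6-(enolendo)-exo-trig mode. The single new stereocentre (the methyl-bearing C5, set by unselective protonation) should form racemic and is erased on aromatisation in step 2. The step needs 1,4- over 1,2-addition, secured by the soft doubly stabilised anion and the unhindered β-carbon, and closure from the methyl and not the methine α-carbon, secured because the methine enolate could only form a four-membered ring and the dithiane carbon carries no hydrogen; irreversible deprotonation of the 1,3-dione product should pull the reversible Michael and enolate equilibria forward.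

Step 2
Reactants: 4 (±)-10-methyl-1,5-dithiaspiro[5.5]undecane-7,9-dione
Product: 7 2-hydroxy-5-methylcyclohexa-2,5-diene-1,4-dione, via trione 5 (not isolated), via benzenetriol 6 (not isolated)
Conditions: (NH4)2Ce(NO3)6 (4.5 equiv), MeCN/H2O (4:1), 0 °C to rt
Reagents that add atoms: water, O
Why: Oxidative dethioacetalisation by tetravalent cerium frees the C1 carbonyl (oxygen from water), the 1,2,4-trione 5 enolises to the aromatic triol 6, and the same oxidant takes 6 to the para-quinone (hydroquinone-to-quinone oxidation), which erases the C5 stereocentre.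

Step 3
Reactants: 7 2-hydroxy-5-methylcyclohexa-2,5-diene-1,4-dione
Product: 8 2-methoxy-5-methylcyclohexa-2,5-diene-1,4-dione
Conditions: MeOH, H2SO4 (cat.), reflux
Reagents that add atoms: methanol, CO
Why: The 2-hydroxyquinone is a vinylogous carboxylic acid, so acid-catalysed Fischer-type esterification with methanol under thermodynamic control should give the 2-methoxy-1,4-quinone rather than the ether of the 1,2-quinone tautomer.

Step 4
Reactants: 8 2-methoxy-5-methylcyclohexa-2,5-diene-1,4-dione; 9 hexacosanoic acid
Product: 10 2-methoxy-5-methyl-6-pentacosylcyclohexa-2,5-diene-1,4-dione (the target, also named 5-methoxy-2-methyl-3-pentacosyl-1,4-benzoquinone)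
Conditions: AgNO3 (0.3 equiv), (NH4)2S2O8 (1.5 equiv), MeCN/H2O/PhCl, 80 °C
Reagents that add atoms: none
Why: Silver-catalysed decarboxylative radical alkylation of a quinone (Jacobsen–Torssell variant of the Kochi decarboxylation): peroxodisulfate raises the silver to the divalent state, which oxidises the carboxylate of 9; loss of CO2 gives the nucleophilic pentacosyl radical, which should add at C6, the only unsubstituted carbon of the electron-poor methyl-bearing double bond (C3 is the electron-rich α-carbon of the vinylogous ester), and re-oxidation of the adduct restores the quinone.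

Compound list
1 | 3-methylbut-3-en-2-one | CC(=O)C(C)=C | starting material
2 | ethyl 1,3-dithiane-2-carboxylate | CCOC(=O)C1SCCCS1 | starting material
3 | ethyl 2-(2-methyl-3-oxobutyl)-1,3-dithiane-2-carboxylate (racemic) | CCOC(=O)C1(CC(C)C(C)=O)SCCCS1 | intermediate
4 | 10-methyl-1,5-dithiaspiro[5.5]undecane-7,9-dione (racemic) | CC1CC2(SCCCS2)C(=O)CC1=O | intermediate
5 | 5-methylcyclohexane-1,2,4-trione (racemic) | CC1CC(=O)C(=O)CC1=O | intermediate
6 | 5-methylbenzene-1,2,4-triol | Cc1cc(O)c(O)cc1O | intermediate
7 | 2-hydroxy-5-methylcyclohexa-2,5-diene-1,4-dione | CC1=CC(=O)C(O)=CC1=O | intermediate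
8 | 2-methoxy-5-methylcyclohexa-2,5-diene-1,4-dione | CC1=CC(=O)C(OC)=CC1=O | intermediate
9 | hexacosanoic acid | CCCCCCCCCCCCCCCCCCCCCCCCCC(=O)O | starting material
10 | 2-methoxy-5-methyl-6-pentacosylcyclohexa-2,5-diene-1,4-dione | CCCCCCCCCCCCCCCCCCCCCCCCCC1=C(C)C(=O)C=C(OC)C1=O | target

Total step count: 4
Longest linear sequence: 4 steps (1 and 2 → 4 → 7 → 8 → 10)

Steps most likely to fail

1. Step 4. The pentacosyl radical may add at C3 as well as at C6, may dimerise or be oxidised before it meets the quinone, and the waxy C26 acid may stay out of the aqueous phase so that conversion stalls.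
Fallback (chain before ring; sets out from 2, returns at 10): purchased hexacosan-1-ol is oxidised (TEMPO cat., PhI(OAc)2, CH2Cl2) to hexacosanal F1. With the purchased stabilised ylide 3-(triphenylphosphoranylidene)butan-2-one (toluene, reflux), F1 should give (E)-3-methylnonacos-3-en-2-one F2. The same KOt-Bu Michael–Claisen annulation with 2 should then pass through ethyl 2-(3-methyl-2-oxononacosan-4-yl)-1,3-dithiane-2-carboxylate F3 to 10-methyl-11-pentacosyl-1,5-dithiaspiro[5.5]undecane-7,9-dione F4 (mixture of diastereomers, both stereocentres erased later). (NH4)2Ce(NO3)6 in aqueous MeCN/THF should take F4 through 5-methyl-6-pentacosylcyclohexane-1,2,4-trione F5 and 5-methyl-6-pentacosylbenzene-1,2,4-triol F6 to 2-hydroxy-5-methyl-6-pentacosylcyclohexa-2,5-diene-1,4-dione F7, and MeOH/H2SO4 should methylate F7 to 10. The chain is then fixed at C6 by the Wittig–Michael sequence, with no regiochemical question.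

2. Step 1. The enone may polymerise under the anionic conditions, the dione enolate may add to a second molecule of 1, or adduct 3 may revert by retro-Michael cleavage at the temperature the hindered Claisen closure needs.
Fallback (a nitronate in place of the dithiane anion; sets out from 1, returns at 7): purchased ethyl nitroacetate adds to 1 under Et3N catalysis to give ethyl 4-methyl-2-nitro-5-oxohexanoate F8 (mixture of diastereomers). Ozonolysis of its sodium nitronate (NaOMe, MeOH; O3, −78 °C; Me2S), a Nef-type conversion, should give ethyl 4-methyl-2,5-dioxohexanoate F9 (racemic). KOt-Bu in THF then closes the same C2–C3 bond by Claisen attack of the methyl ketone on the unhindered α-keto ester to give trione 5, which enolises to triol 6 and is oxidised by air on work-up to 7.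

3. Step 2. The tetravalent cerium may over-oxidise the electron-rich enol or the hydroxyquinone, and liberated thiol may add back to the quinone.
Fallback (hydrolysis and oxidation separated; sets out from 4, returns at 7): thiophile-assisted, non-oxidative hydrolysis with Hg(ClO4)2/CaCO3 in aqueous THF (divalent mercury binds the dithiol) should give 5 and hence triol 6 with no oxidant present. After the mercury thiolate is filtered off, 6 is oxidised on its own with aqueous FeCl3 to 7. No new compound is made.

Further compounds
F1 | step 4 | hexacosanal | CCCCCCCCCCCCCCCCCCCCCCCCCC=O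
F2 | step 4 | (E)-3-methylnonacos-3-en-2-one | CC(=O)/C(C)=C/CCCCCCCCCCCCCCCCCCCCCCCCC
F3 | step 4 | ethyl 2-(3-methyl-2-oxononacosan-4-yl)-1,3-dithiane-2-carboxylate (mixture of diastereomers) | CCOC(=O)C1(SCCCS1)C(CCCCCCCCCCCCCCCCCCCCCCCCC)C(C)C(C)=O
F4 | step 4 | 10-methyl-11-pentacosyl-1,5-dithiaspiro[5.5]undecane-7,9-dione (mixture of diastereomers) | CCCCCCCCCCCCCCCCCCCCCCCCCC1C(C)C(=O)CC(=O)C12SCCCS2
F5 | step 4 | 5-methyl-6-pentacosylcyclohexane-1,2,4-trione (mixture of diastereomers) | CCCCCCCCCCCCCCCCCCCCCCCCCC1C(C)C(=O)CC(=O)C1=O
F6 | step 4 | 5-methyl-6-pentacosylbenzene-1,2,4-triol | CCCCCCCCCCCCCCCCCCCCCCCCCc1c(C)c(O)cc(O)c1O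
F7 | step 4 | 2-hydroxy-5-methyl-6-pentacosylcyclohexa-2,5-diene-1,4-dione | CCCCCCCCCCCCCCCCCCCCCCCCCC1=C(C)C(=O)C=C(O)C1=O
F8 | step 1 | ethyl 4-methyl-2-nitro-5-oxohexanoate (mixture of diastereomers) | CCOC(=O)C([N+](=O)[O-])CC(C)C(C)=O
F9 | step 1 | ethyl 4-methyl-2,5-dioxohexanoate (racemic) | CCOC(=O)C(=O)CC(C)C(C)=O
F0 | step 2 | none | none
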